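Ring C is disconnected at O1–C2 and C3–C4. The atoms O1–C8a–C4a–C4 are treated as the oxa-diene of an ortho-quinone methide carried by the electron-rich ring A, and C2–C3 as the vinyl group of a catechol styrene. One chiral-acid-catalysed oxa-(4+2) cycloaddition forms both bonds, closes ring C, fixes the 6-prenyl regiochemistry and sets C2 (S). C4 arrives as a methyl ether at the alcohol oxidation level and is oxidised to the ketone afterwards. The precursor is a 3-prenyl-2,4-bis(silyloxy)-6-hydroxybenzaldehyde whose single free phenol sits next to the future C8–H, reached by ortho-formylation of a symmetric 4-prenyl-3,5-bis(silyloxy)phenol.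

Key step: step 9

Assumption: the catalyst, in the enantiomer chosen to deliver the 2S series, is taken to act through the endo (2,4-cis) mode; any C4 epimer of the cycloadduct is carried on because C4 is oxidised later.

Abbreviations: TBS = tert-butyldimethylsilyl; MOM = methoxymethyl; prenyl = 3-methylbut-2-enyl; DDQ = 2,3-dichloro-5,6-dicyano-1,4-benzoquinone.

Step 1
Reactants: 1 resorcinol
Product: 2 1,3-bis(methoxymethoxy)benzene
Conditions: NaH, MOMCl, DMF, 0 °C to rt
Reagents that add atoms: chloromethyl methyl ether, COCCl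
Why: Double Williamson O-alkylation of the bis-phenoxide installs two MOM acetals, which are needed as ortho-directing groups because direct prenylation of resorcinol would go to C4 and not to C2.

Step 2
Reactants: 2 1,3-bis(methoxymethoxy)benzene; 3 prenyl bromide
Product: 5 1,3-bis(methoxymethoxy)-2-prenylbenzene, via aryllithium 4 (not isolated)
Conditions: n-BuLi, THF, 0 °C to rt; then CuI (10 mol %), prenyl bromide, −78 °C to rt
Reagents that add atoms: prenyl bromide 3, CC(C)=CCBr
Why: Directed ortho-metalation, in which both MOM ethers direct lithiation to the shared C2 position, followed by SN2 alkylation at the primary carbon of the allylic bromide, places the prenyl group between the two oxygens.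

Step 3
Reactants: 5 1,3-bis(methoxymethoxy)-2-prenylbenzene
Product: 6 2-prenylresorcinol
Conditions: HCl (0.5 M), MeOH, rt
Reagents that add atoms: none
Why: Acid-catalysed acetal methanolysis releases both phenols, and dilute acid at room temperature should not protonate the trisubstituted alkene, so cyclisation to the chroman is expected to stay minor.

Step 4
Reactants: 6 2-prenylresorcinol
Product: 7 1,3-bis(tert-butyldimethylsilyloxy)-2-prenylbenzene
Conditions: TBSCl, imidazole, DMF, rt
Reagents that add atoms: tert-butyldimethylsilyl chloride, CC(C)(C)[Si](C)(C)Cl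
Why: Imidazole-promoted O-silylation gives aryl silyl ethers that tolerate the later acid catalysis and oxidation and are removed at the end by fluoride without acid or base.

Step 5
Reactants: 7 1,3-bis(tert-butyldimethylsilyloxy)-2-prenylbenzene
Product: 9 3,5-bis(tert-butyldimethylsilyloxy)-4-prenylphenol, via arylboronate 8 (not isolated)
Conditions: [Ir(OMe)(cod)]2 (1.5 mol %), 4,4′-di-tert-butyl-2,2′-bipyridine (3 mol %), B2pin2, THF, 50 °C; then NaBO3·4H2O, THF/H2O, rt
Reagents that add atoms: sodium perborate, [Na+].[Na+].O[B-]1(O)OO[B-](O)(O)OO1 (phenol oxygen); bis(pinacolato)diboron, CC1(C)OB(OC1(C)C)B1OC(C)(C)C(C)(C)O1 (boron of intermediate 8 only)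
Why: Sterically governed iridium-catalysed aromatic C–H borylation selects the only C–H without an ortho substituent (C5, meta to both silyloxy groups), and mild perborate oxidation of the C–B bond gives the symmetric phenol without touching the trisubstituted alkene.

Step 6
Reactants: 9 3,5-bis(tert-butyldimethylsilyloxy)-4-prenylphenol
Product: 11 6-hydroxy-2,4-bis(tert-butyldimethylsilyloxy)-3-prenylbenzaldehyde, via salicyl alcohol 10 (not isolated)
Conditions: MgCl2, Et3N, (CH2O)n, THF, 65 °C
Reagents that add atoms: paraformaldehyde (as formaldehyde), C=O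
Why: In this Casnati–Skattebøl ortho-formylation the magnesium phenoxide delivers formaldehyde to one of the two symmetry-equivalent ortho carbons and a second formaldehyde oxidises the benzylic alkoxide by hydride transfer, so the aldehyde ends between the free phenol and one silyloxy group.

Step 7
Reactants: 12 3,4-dihydroxybenzaldehyde
Product: 13 3,4-bis(tert-butyldimethylsilyloxy)benzaldehyde
Conditions: TBSCl, imidazole, DMF, rt
Reagents that add atoms: tert-butyldimethylsilyl chloride, CC(C)(C)[Si](C)(C)Cl
Why: Standard imidazole-promoted silylation masks the catechol, which would otherwise quench the ylide in step 8 and compete as a nucleophile in step 9.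

Step 8
Reactants: 13 3,4-bis(tert-butyldimethylsilyloxy)benzaldehyde
Product: 14 3,4-bis(tert-butyldimethylsilyloxy)styrene
Conditions: Ph3PCH3Br, n-BuLi, THF, 0 °C; then 13, 0 °C to rt
Reagents that add atoms: methyltriphenylphosphonium bromide, C[P+](c1ccccc1)(c1ccccc1)c1ccccc1.[Br-]
Why: Wittig methylenation with the preformed, alkoxide-free ylide converts the aldehyde into the styrene while the aryl silyl ethers stay intact.

Step 9
Reactants: 11 6-hydroxy-2,4-bis(tert-butyldimethylsilyloxy)-3-prenylbenzaldehyde; 14 3,4-bis(tert-butyldimethylsilyloxy)styrene; 15 trimethyl orthoformate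
Product: 18 (2S,4S)-4-methoxy-5,7,3′,4′-tetrakis(tert-butyldimethylsilyloxy)-6-prenylflavan, via dimethyl acetal 16 (not isolated), via methoxy ortho-quinone methide 17 (not isolated)
Conditions: 3,3′-bis(2,4,6-triisopropylphenyl)-1,1′-bi-2-naphthol N-triflyl phosphoramide (10 mol %, the enantiomer that gives 18), HC(OMe)3 (1.5 equiv), 14 (1.5 equiv), 5 Å molecular sieves, toluene, −40 °C; Et3N quench
Reagents that add atoms: trimethyl orthoformate 15, COC(OC)OC
Why: Proposed new method: the acid should convert 11 and 15 into acetal 16 and ionise it to the O-protonated form of 17, a 2-hydroxyaryl(methoxy)carbenium ion hydrogen-bonded through its phenol to the chiral phosphoramide anion; the CH2 terminus of styrene 14 attacks the carbenium carbon (C4) and the benzylic cation developing at C2, stabilised by the para silyloxy group of ring B, is captured by the phenol oxygen O1. The closest known reaction types are the achiral acid-catalysed oxa-(4+2) cycloadditions of salicylaldehyde–orthoformate-derived ortho-quinone methides with styrenes, which give racemic 4-alkoxyflavans, and chiral phosphoric acid-catalysed cycloadditions of ortho-quinone methides from ortho-hydroxybenzyl alcohols with styrenes; their combination under asymmetric counter-anion control is the untested part. Ring C closes as a six-membered pyran in an asynchronous inverse-demand hetero-Diels–Alder mode, C3–C4 first and then 6-exo-type O1–C2 closure onto the C2 cation. C2 (S) is controlled by the chiral anion, which blocks one face of the planar heterodiene and favours the endo approach of the aryl group, and C4 (S, 2,4-cis) follows from that endo geometry, although C4 is a throw-away stereocentre that step 10 flattens. Regiochemistry needs no catalyst control: the polarity pairs the nucleophilic styrene terminus with the carbenium carbon, and 11 has one free phenol only, the one beside the future C8–H, so O1 and hence the 6-prenyl pattern are fixed by the substrate. The selectivity that matters is the enantiomeric purity at C2, which requires a tight ion pair and a short-lived C2 cation, and low temperature, toluene and sieves that take up methanol are chosen to secure this and to stop the acid-labile product ether from ionising again.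

Step 10
Reactants: 18 (2S,4S)-4-methoxy-5,7,3′,4′-tetrakis(tert-butyldimethylsilyloxy)-6-prenylflavan
Product: 20 (2S)-5,7,3′,4′-tetrakis(tert-butyldimethylsilyloxy)-6-prenylflavanone, via hemiketal 19 (not isolated)
Conditions: DDQ (1.3 equiv), CH2Cl2/pH 7 phosphate buffer (10:1), 0 °C to rt
Reagents that add atoms: water, O
Why: DDQ abstracts the C4 hydride, which is benzylic to the trioxygenated ring A and α to the methoxy oxygen (the oxidative benzylic-ether cleavage known for C4 of 5,7-dioxygenated flavans), water traps the methoxycarbenium ion and the hemiketal loses methanol, so both C4 epimers converge on the ketone while C2 is untouched.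

Step 11
Reactants: 20 (2S)-5,7,3′,4′-tetrakis(tert-butyldimethylsilyloxy)-6-prenylflavanone
Product: 21 (2S)-5,7,3′,4′-tetrahydroxy-6-prenylflavanone
Conditions: Et3N·3HF, THF, 0 °C to rt
Reagents that add atoms: none
Why: Buffered fluoride cleaves the four aryl silyl ethers under near-neutral conditions, which avoids base-induced ring opening to the chalcone (racemisation at C2) and acid-induced cyclisation of the prenyl group onto the 5- or 7-hydroxyl.

Compound list
1 | resorcinol | Oc1cccc(O)c1 | starting material
2 | 1,3-bis(methoxymethoxy)benzene | COCOc1cccc(OCOC)c1 | intermediate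
3 | prenyl bromide (1-bromo-3-methylbut-2-ene) | CC(C)=CCBr | starting material
4 | 2,6-bis(methoxymethoxy)phenyllithium | [Li]c1c(OCOC)cccc1OCOC | intermediate (not isolated)
5 | 1,3-bis(methoxymethoxy)-2-(3-methylbut-2-enyl)benzene | COCOc1cccc(OCOC)c1CC=C(C)C | intermediate
6 | 2-(3-methylbut-2-enyl)benzene-1,3-diol (2-prenylresorcinol) | CC(C)=CCc1c(O)cccc1O | intermediate
7 | 1,3-bis(tert-butyldimethylsilyloxy)-2-(3-methylbut-2-enyl)benzene | CC(C)=CCc1c(O[Si](C)(C)C(C)(C)C)cccc1O[Si](C)(C)C(C)(C)C | intermediate
8 | 2-[3,5-bis(tert-butyldimethylsilyloxy)-4-(3-methylbut-2-enyl)phenyl]-4,4,5,5-tetramethyl-1,3,2-dioxaborolane | CC(C)=CCc1c(O[Si](C)(C)C(C)(C)C)cc(B2OC(C)(C)C(C)(C)O2)cc1O[Si](C)(C)C(C)(C)C | intermediate (not isolated)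
9 | 3,5-bis(tert-butyldimethylsilyloxy)-4-(3-methylbut-2-enyl)phenol | CC(C)=CCc1c(O[Si](C)(C)C(C)(C)C)cc(O)cc1O[Si](C)(C)C(C)(C)C | intermediate
10 | 2-(hydroxymethyl)-3,5-bis(tert-butyldimethylsilyloxy)-4-(3-methylbut-2-enyl)phenol (present as its magnesium salt) | OCc1c(O)cc(O[Si](C)(C)C(C)(C)C)c(CC=C(C)C)c1O[Si](C)(C)C(C)(C)C | intermediate (not isolated)
11 | 6-hydroxy-2,4-bis(tert-butyldimethylsilyloxy)-3-(3-methylbut-2-enyl)benzaldehyde | O=Cc1c(O)cc(O[Si](C)(C)C(C)(C)C)c(CC=C(C)C)c1O[Si](C)(C)C(C)(C)C | intermediate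
12 | 3,4-dihydroxybenzaldehyde | O=Cc1ccc(O)c(O)c1 | starting material
13 | 3,4-bis(tert-butyldimethylsilyloxy)benzaldehyde | O=Cc1ccc(O[Si](C)(C)C(C)(C)C)c(O[Si](C)(C)C(C)(C)C)c1 | intermediate
14 | 3,4-bis(tert-butyldimethylsilyloxy)styrene | C=Cc1ccc(O[Si](C)(C)C(C)(C)C)c(O[Si](C)(C)C(C)(C)C)c1 | intermediate
15 | trimethyl orthoformate | COC(OC)OC | starting material
16 | 2-(dimethoxymethyl)-3,5-bis(tert-butyldimethylsilyloxy)-4-(3-methylbut-2-enyl)phenol | COC(OC)c1c(O)cc(O[Si](C)(C)C(C)(C)C)c(CC=C(C)C)c1O[Si](C)(C)C(C)(C)C | intermediate (not isolated)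
17 | 6-(methoxymethylidene)-3,5-bis(tert-butyldimethylsilyloxy)-4-(3-methylbut-2-enyl)cyclohexa-2,4-dien-1-one (reacts as its O-protonated carbenium ion paired with the catalyst anion) | COC=C1C(=O)C=C(O[Si](C)(C)C(C)(C)C)C(CC=C(C)C)=C1O[Si](C)(C)C(C)(C)C | intermediate (not isolated)
18 | (2S,4S)-4-methoxy-5,7,3′,4′-tetrakis(tert-butyldimethylsilyloxy)-6-(3-methylbut-2-enyl)flavan | CO[C@H]1C[C@@H](c2ccc(O[Si](C)(C)C(C)(C)C)c(O[Si](C)(C)C(C)(C)C)c2)Oc2cc(O[Si](C)(C)C(C)(C)C)c(CC=C(C)C)c(O[Si](C)(C)C(C)(C)C)c12 | intermediate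
19 | (2S)-4-hydroxy-4-methoxy-5,7,3′,4′-tetrakis(tert-butyldimethylsilyloxy)-6-(3-methylbut-2-enyl)flavan (C4 undefined) | COC1(O)C[C@@H](c2ccc(O[Si](C)(C)C(C)(C)C)c(O[Si](C)(C)C(C)(C)C)c2)Oc2cc(O[Si](C)(C)C(C)(C)C)c(CC=C(C)C)c(O[Si](C)(C)C(C)(C)C)c12 | intermediate (not isolated)
20 | (2S)-5,7,3′,4′-tetrakis(tert-butyldimethylsilyloxy)-6-(3-methylbut-2-enyl)flavanone | CC(C)=CCc1c(O[Si](C)(C)C(C)(C)C)cc2c(c1O[Si](C)(C)C(C)(C)C)C(=O)C[C@@H](c1ccc(O[Si](C)(C)C(C)(C)C)c(O[Si](C)(C)C(C)(C)C)c1)O2 | intermediate
21 | (2S)-2-(3,4-dihydroxyphenyl)-5,7-dihydroxy-6-(3-methylbut-2-enyl)-2,3-dihydrochromen-4-one | CC(C)=CCc1c(O)cc2c(c1O)C(=O)C[C@@H](c1ccc(O)c(O)c1)O2 | target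

Total step count: 11 steps.
Longest linear sequence: 9 steps (steps 1–6, then 9–11); steps 7–8 make the styrene in parallel.

Steps most likely to fail

Step 9. The cycloaddition may proceed with poor enantiofacial control through a long-lived C2 cation. The catalyst may be deactivated by O-methylation from the orthoformate, the styrene may oligomerise cationically, and the product ether may ionise again and couple at C8. Fallback with known chemistry: setting out from 11, 14 and 15, the three components are joined by the achiral variant (Sc(OTf)3, 10 mol %, CH2Cl2, 0 °C), passing through 16 and 17. This should give racemic 4-methoxy-5,7,3′,4′-tetrakis(tert-butyldimethylsilyloxy)-6-prenylflavan F1 as a mixture of C4 epimers. Oxidation with DDQ in buffered wet CH2Cl2, as in step 10, passes through the racemic hemiketal F2 and should merge the epimers into racemic 5,7,3′,4′-tetrakis(tert-butyldimethylsilyloxy)-6-prenylflavanone F3. Preparative HPLC on an amylose tris(3,5-dimethylphenylcarbamate) phase then separates the (2R)-5,7,3′,4′-tetrakis(tert-butyldimethylsilyloxy)-6-prenylflavanone F4, which is discarded, from the (2S)-enantiomer, and the route is rejoined at 20.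

Step 10. Hydride abstraction may occur at the prenyl methylene or at C2 in place of C4. It may be slow for an epimer whose C4–H lies in the plane of ring A, or oxidation may run on towards the flavone. Fallback: setting out from 18, the benzylic methyl ether is solvolysed by SN1 hydrolysis (pyridinium p-toluenesulfonate, acetone/water, 40 °C) to (2S)-5,7,3′,4′-tetrakis(tert-butyldimethylsilyloxy)-6-prenylflavan-4-ol F5, either C4 epimer. The secondary benzylic alcohol is then oxidised with Dess–Martin periodinane (NaHCO3, CH2Cl2, 0 °C), which returns to the route at 20.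

Step 5. The iridium boryl and hydride species may hydroborate or isomerise the prenyl double bond during C–H borylation. Fallback, which keeps the alkene away from the iridium catalyst: setting out from 1, iodination (I2, NaHCO3, water, 0 °C) gives 2-iodoresorcinol F6. Silylation (TBSCl, imidazole, DMF) gives 1,3-bis(tert-butyldimethylsilyloxy)-2-iodobenzene F7. The same C5 borylation ([Ir(OMe)(cod)]2, 4,4′-di-tert-butyl-2,2′-bipyridine, B2pin2) gives the arylboronate F8, which is not isolated, and perborate oxidation gives 3,5-bis(tert-butyldimethylsilyloxy)-4-iodophenol F9. Stille coupling with tributyl(3-methylbut-2-enyl)stannane (Pd(PPh3)4, toluene, 100 °C) then installs the prenyl group at the iodine-bearing carbon and returns to the route at 9.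

Further compounds
F1 | step 9 | racemic 4-methoxy-5,7,3′,4′-tetrakis(tert-butyldimethylsilyloxy)-6-(3-methylbut-2-enyl)flavan (C4 epimers) | COC1CC(c2ccc(O[Si](C)(C)C(C)(C)C)c(O[Si](C)(C)C(C)(C)C)c2)Oc2cc(O[Si](C)(C)C(C)(C)C)c(CC=C(C)C)c(O[Si](C)(C)C(C)(C)C)c12
F2 | step 9 | racemic 4-hydroxy-4-methoxy-5,7,3′,4′-tetrakis(tert-butyldimethylsilyloxy)-6-(3-methylbut-2-enyl)flavan (not isolated) | COC1(O)CC(c2ccc(O[Si](C)(C)C(C)(C)C)c(O[Si](C)(C)C(C)(C)C)c2)Oc2cc(O[Si](C)(C)C(C)(C)C)c(CC=C(C)C)c(O[Si](C)(C)C(C)(C)C)c12
F3 | step 9 | racemic 5,7,3′,4′-tetrakis(tert-butyldimethylsilyloxy)-6-(3-methylbut-2-enyl)flavanone | CC(C)=CCc1c(O[Si](C)(C)C(C)(C)C)cc2c(c1O[Si](C)(C)C(C)(C)C)C(=O)CC(c1ccc(O[Si](C)(C)C(C)(C)C)c(O[Si](C)(C)C(C)(C)C)c1)O2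
F4 | step 9 | (2R)-5,7,3′,4′-tetrakis(tert-butyldimethylsilyloxy)-6-(3-methylbut-2-enyl)flavanone | CC(C)=CCc1c(O[Si](C)(C)C(C)(C)C)cc2c(c1O[Si](C)(C)C(C)(C)C)C(=O)C[C@H](c1ccc(O[Si](C)(C)C(C)(C)C)c(O[Si](C)(C)C(C)(C)C)c1)O2
F5 | step 10 | (2S)-5,7,3′,4′-tetrakis(tert-butyldimethylsilyloxy)-6-(3-methylbut-2-enyl)flavan-4-ol (C4 undefined) | OC1C[C@@H](c2ccc(O[Si](C)(C)C(C)(C)C)c(O[Si](C)(C)C(C)(C)C)c2)Oc2cc(O[Si](C)(C)C(C)(C)C)c(CC=C(C)C)c(O[Si](C)(C)C(C)(C)C)c12
F6 | step 5 | 2-iodoresorcinol | Oc1cccc(O)c1I
F7 | step 5 | 1,3-bis(tert-butyldimethylsilyloxy)-2-iodobenzene | CC(C)(C)[Si](C)(C)Oc1cccc(O[Si](C)(C)C(C)(C)C)c1I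
F8 | step 5 | 2-[3,5-bis(tert-butyldimethylsilyloxy)-4-iodophenyl]-4,4,5,5-tetramethyl-1,3,2-dioxaborolane (not isolated) | CC(C)(C)[Si](C)(C)Oc1cc(B2OC(C)(C)C(C)(C)O2)cc(O[Si](C)(C)C(C)(C)C)c1I
F9 | step 5 | 3,5-bis(tert-butyldimethylsilyloxy)-4-iodophenol | CC(C)(C)[Si](C)(C)Oc1cc(O)cc(O[Si](C)(C)C(C)(C)C)c1I
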